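**Retrosynthetic overview**

1. Feature: in the ring (C1 ketone, C2=C3 alkene, C4 carbinol, C5 CH2, C6 tertiary carbinol) the C6–OH sits α to the C1 ketone of a cyclohex-2-enone. This is the array a 1-alkyl-7-oxabicyclo[2.2.1]heptan-2-one releases on β-elimination, so the C6 oxygen is traced back to a furan ring oxygen and the cis C4–OH/C6–OH pair to an exo substituent.
2. Last disconnections: the C3–O bridge bond (β-elimination, step 13) and C4–O (Baeyer–Villiger oxidation of an exo acetyl group, with retention).
3. Key disconnection: C5–C6 and C3–C4 by Diels–Alder addition of but-3-en-2-one 14 to the 2-alkyl-3-methoxyfuran 13.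
4. Furan 13: the C1'–furan bond by opening of (S)-oxirane 10 with 2-lithio-3-methoxyfuran; 10 from (S)-epichlorohydrin (source of C2') and the Grignard reagent of 1-bromotetradec-7-yne.
5. Ring order: the furan is bought (3-bromofuran); the carbocycle is formed once, inside oxa-bridged bicycle 15 (step 7); the bridge is opened to the monocyclic enone in step 13.

Key step: step 7

Remark on the chemistry: a peracid Baeyer–Villiger oxidation cannot be expected to spare a cis-dialkyl alkene or an enol ether, so the (10Z)-alkene is carried as the alkyne up to a Lindlar reduction (step 10) and the ring enol ether is turned into its dimethyl ketal (step 8) before the oxidation.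

Numbering: target ring C1–C6 and chain C1'–C17' as above. For the bicycles the numbering of 15 is kept: C1 = alkyl-bearing bridgehead (target C6), C2 = target C1, C3 = target C2, C4 = target C3, C5 = target C4, C6 = target C5, O7 = target C6–O.

**Route**

Step 1
Reactants: 1 3-bromofuran
Product: 2 3-methoxyfuran
Conditions: NaOMe (3 equiv), CuBr (copper monobromide, 10 mol %), MeOH/NMP, 110 °C, sealed vessel; distillation
Reagents that add atoms: sodium methoxide, [Na+].[O-]C
Why: Copper-catalysed Ullmann-type etherification replaces the bromide at the furan β-position, which is inert to direct substitution, by methoxide.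

Step 2
Reactants: 3 oct-1-yne, 4 1,6-dibromohexane
Product: 6 1-bromotetradec-7-yne, via lithium oct-1-yn-1-ide 5 (not isolated)
Conditions: n-BuLi, THF, −78 to 0 °C; then 4 (3 equiv), DMPU, 0 °C to rt
Reagents that add atoms: none
Why: Acetylide alkylation (SN2 on a primary bromide in THF/DMPU); the excess of 4 suppresses double alkylation.

Step 3
Reactants: 6 1-bromotetradec-7-yne, 7 (S)-epichlorohydrin
Product: 9 (2S)-1-chloroheptadec-10-yn-2-ol, via tetradec-7-yn-1-ylmagnesium bromide 8 (not isolated)
Conditions: Mg, THF, rt to 40 °C; then CuI (copper monoiodide, 10 mol %), 7, THF, −40 to 0 °C; H2O then dilute aq. NH4Cl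
Reagents that add atoms: none
Why: Copper-catalysed Grignard opening of the epoxide at its unsubstituted carbon (SN2) leaves the C–Cl bond and the stereocentre untouched, so the future C2' configuration comes from (S)-epichlorohydrin (the descriptor stays S because CH2Cl keeps its rank above the new chain).

Step 4
Reactants: 9 (2S)-1-chloroheptadec-10-yn-2-ol
Product: 10 (2S)-2-(pentadec-8-yn-1-yl)oxirane
Conditions: NaOH (powdered), Et2O, rt
Reagents that add atoms: none
Why: Intramolecular Williamson etherification (the alkoxide displaces the primary chloride) closes the oxirane without touching the stereocentre, which stays S.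

Step 5
Reactants: 2 3-methoxyfuran, 10 (2S)-2-(pentadec-8-yn-1-yl)oxirane
Product: 12 (2S)-1-(3-methoxyfuran-2-yl)heptadec-10-yn-2-ol, via 2-lithio-3-methoxyfuran 11 (not isolated)
Conditions: 2 (1.3 equiv), n-BuLi, THF, −78 to 0 °C; then 10, 0 °C to rt; H2O
Reagents that add atoms: none
Why: Directed lithiation occurs at the furan α-carbon flanked by the ring oxygen and the methoxy group, and the heteroaryllithium opens the terminal epoxide at CH2 (SN2), so the carbinol centre is retained as S.

Step 6
Reactants: 12 (2S)-1-(3-methoxyfuran-2-yl)heptadec-10-yn-2-ol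
Product: 13 tert-butyl{[(2S)-1-(3-methoxyfuran-2-yl)heptadec-10-yn-2-yl]oxy}dimethylsilane
Conditions: TBSCl, imidazole, DMF, rt
Reagents that add atoms: tert-butyldimethylsilyl chloride, CC(C)(C)[Si](C)(C)Cl
Why: Imidazole-promoted silylation of a secondary alcohol; the silyl ether keeps the hydroxyl from adding to the enol ether in step 8 and should survive steps 7 to 11.

Step 7
Reactants: 13 tert-butyl{[(2S)-1-(3-methoxyfuran-2-yl)heptadec-10-yn-2-yl]oxy}dimethylsilane, 14 but-3-en-2-one
Product: 15 1-[(1S,4R,5S)-1-[(2S)-2-(tert-butyldimethylsilyloxy)heptadec-10-yn-1-yl]-2-methoxy-7-oxabicyclo[2.2.1]hept-2-en-5-yl]ethan-1-one (acetyl exo, syn to O7)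
Conditions: 14 (8 equiv), BHT (trace), neat, rt, dark, until the isomer composition no longer changes; excess 14 removed cold in vacuo; chromatography on Et3N-treated SiO2
Reagents that add atoms: none
Why: The electron-rich furan (largest HOMO coefficient at the alkyl-bearing carbon next to the methoxy group) and the enone (largest LUMO coefficient at CH2) combine in a concerted, asynchronous, suprafacial [4+2] cycloaddition; the closest known reaction type is the Diels–Alder reaction of 3-alkoxyfurans with acceptor alkenes. The six-membered carbocycle (target C1 to C6) is closed by this intermolecular cycloaddition, which forms C5–C6 and C3–C4 together and leaves the furan oxygen as a one-atom bridge between C3 and C6. Regioselectivity is needed and is secured by the methoxy group, which sends the substituted furan terminus to the unsubstituted enone carbon, also the less hindered orientation. The bridgeheads (target C6 and C3) are fixed relative to each other by the suprafacial addition, and C4 is set by the exo preference: such furan adducts revert and re-form near room temperature, so the more stable exo isomer (acetyl syn to the oxygen bridge, hence cis to the later C6–OH) should accumulate. Which furan face is attacked is not controlled by the C2' silyloxy centre, so 15 and its exo diastereomer of opposite bridgehead sense are both expected and are separated by chromatography. Unwanted isomers can be cracked back to 13 and 14 by gentle heating and resubmitted.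

Step 8
Reactants: 15 exo-acetyl enol ether adduct
Product: 16 1-[(1S,4R,5S)-1-[(2S)-2-(tert-butyldimethylsilyloxy)heptadec-10-yn-1-yl]-2,2-dimethoxy-7-oxabicyclo[2.2.1]heptan-5-yl]ethan-1-one
Conditions: MeOH, PPTS (5 mol %), CH2Cl2, 0 °C; Et3N quench
Reagents that add atoms: methanol, CO
Why: Acid-catalysed Markovnikov addition of methanol to the enol ether (protonation at C3, capture of the C2 oxocarbenium ion) gives the dimethyl ketal, which removes the electron-rich ring alkene before the peracid step, makes cycloreversion impossible and creates no stereocentre.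

Step 9
Reactants: 16 acetyl dimethyl ketal
Product: 17 (1S,4R,5S)-1-[(2S)-2-(tert-butyldimethylsilyloxy)heptadec-10-yn-1-yl]-2,2-dimethoxy-7-oxabicyclo[2.2.1]heptan-5-yl acetate (exo)
Conditions: mCPBA (2.5 equiv), NaHCO3, CH2Cl2, 0 °C to rt
Reagents that add atoms: 3-chloroperoxybenzoic acid, OOC(=O)c1cccc(Cl)c1
Why: Baeyer–Villiger oxidation of the methyl ketone, in which the secondary ring carbon migrates in preference to methyl with retention, so the exo acetyl group becomes the exo acetate (future C4–O); the buffered peracid should leave the ketal, the silyl ether and the internal alkyne alone.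

Step 10
Reactants: 17 alkynyl acetate
Product: 18 (1S,4R,5S)-1-[(2S,10Z)-2-(tert-butyldimethylsilyloxy)heptadec-10-en-1-yl]-2,2-dimethoxy-7-oxabicyclo[2.2.1]heptan-5-yl acetate
Conditions: H2 (1 atm), Pd on CaCO3 poisoned with Pb(OAc)2 (Lindlar catalyst), quinoline, EtOAc, rt
Reagents that add atoms: none
Why: Lindlar semihydrogenation delivers both hydrogens to one face of the alkyne on the poisoned palladium surface and gives the (10Z)-alkene; nothing else reducible is present at this stage.

Step 11
Reactants: 18 (Z)-alkene acetate
Product: 19 (1S,4R,5S)-1-[(2S,10Z)-2-(tert-butyldimethylsilyloxy)heptadec-10-en-1-yl]-2,2-dimethoxy-7-oxabicyclo[2.2.1]heptan-5-ol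
Conditions: K2CO3 (0.2 equiv), MeOH, rt
Reagents that add atoms: none
Why: Base-catalysed transesterification (methanolysis) removes the acetate while the ketal keeps the ring carbonyl masked, so no enolisable ketone is exposed to base.

Step 12
Reactants: 19 silyloxy ketal alcohol
Product: 20 (1R,4R,5S)-5-hydroxy-1-[(2S,10Z)-2-hydroxyheptadec-10-en-1-yl]-7-oxabicyclo[2.2.1]heptan-2-one
Conditions: 1 M aq. HCl, THF, rt
Reagents that add atoms: water, O
Why: Aqueous acid hydrolyses the dimethyl ketal to the ketone and cleaves the secondary silyl ether; both unmaskings are placed here because the saturated oxa-bridged ketone tolerates acid whereas the final hydroxy enone does not.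

Step 13
Reactants: 20 oxa-bridged keto diol
Product: 21 (4S,6R)-4,6-dihydroxy-6-[(2S,10Z)-2-hydroxyheptadec-10-en-1-yl]cyclohex-2-en-1-one (target)
Conditions: DBU (1.1 equiv), CH2Cl2, 0 °C; pH 7 phosphate buffer quench as soon as 20 is consumed
Reagents that add atoms: none
Why: E1cB β-elimination, the known base-induced opening of 7-oxabicyclo[2.2.1]heptan-2-ones: the only enolisable position is C3 of the bicycle (bridgehead C1 has no hydrogen), and its enolate expels the bridging oxygen from C4 with release of strain, giving the target C2=C3 enone while the oxygen stays on the former bridgehead as the C6 hydroxyl; no bond to target C4, C6 or C2' is broken, so their configurations are retained.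

**Compound list**

1 | 3-bromofuran | Brc1ccoc1 | starting material
2 | 3-methoxyfuran | COc1ccoc1 | intermediate
3 | oct-1-yne | CCCCCCC#C | starting material
4 | 1,6-dibromohexane | BrCCCCCCBr | starting material
5 | lithium oct-1-yn-1-ide | CCCCCCC#C[Li] | intermediate
6 | 1-bromotetradec-7-yne | CCCCCCC#CCCCCCCBr | intermediate
7 | (S)-epichlorohydrin, (2S)-2-(chloromethyl)oxirane | ClC[C@@H]1CO1 | starting material
8 | tetradec-7-yn-1-ylmagnesium bromide | CCCCCCC#CCCCCCC[Mg]Br | intermediate
9 | (2S)-1-chloroheptadec-10-yn-2-ol | CCCCCCC#CCCCCCCC[C@H](O)CCl | intermediate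
10 | (2S)-2-(pentadec-8-yn-1-yl)oxirane | CCCCCCC#CCCCCCCC[C@H]1CO1 | intermediate
11 | 2-lithio-3-methoxyfuran | COc1ccoc1[Li] | intermediate
12 | (2S)-1-(3-methoxyfuran-2-yl)heptadec-10-yn-2-ol | CCCCCCC#CCCCCCCC[C@H](O)Cc1occc1OC | intermediate
13 | tert-butyl{[(2S)-1-(3-methoxyfuran-2-yl)heptadec-10-yn-2-yl]oxy}dimethylsilane | CCCCCCC#CCCCCCCC[C@H](O[Si](C)(C)C(C)(C)C)Cc1occc1OC | intermediate
14 | but-3-en-2-one | CC(=O)C=C | starting material
15 | 1-[(1S,4R,5S)-1-[(2S)-2-(tert-butyldimethylsilyloxy)heptadec-10-yn-1-yl]-2-methoxy-7-oxabicyclo[2.2.1]hept-2-en-5-yl]ethan-1-one (exo acetyl) | CCCCCCC#CCCCCCCC[C@H](O[Si](C)(C)C(C)(C)C)C[C@]12C[C@H](C(C)=O)[C@H](O1)C=C2OC | intermediate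
16 | 1-[(1S,4R,5S)-1-[(2S)-2-(tert-butyldimethylsilyloxy)heptadec-10-yn-1-yl]-2,2-dimethoxy-7-oxabicyclo[2.2.1]heptan-5-yl]ethan-1-one | CCCCCCC#CCCCCCCC[C@H](O[Si](C)(C)C(C)(C)C)C[C@]12C[C@H](C(C)=O)[C@H](O1)CC2(OC)OC | intermediate
17 | (1S,4R,5S)-1-[(2S)-2-(tert-butyldimethylsilyloxy)heptadec-10-yn-1-yl]-2,2-dimethoxy-7-oxabicyclo[2.2.1]heptan-5-yl acetate | CCCCCCC#CCCCCCCC[C@H](O[Si](C)(C)C(C)(C)C)C[C@]12C[C@H](OC(C)=O)[C@H](O1)CC2(OC)OC | intermediate
18 | (1S,4R,5S)-1-[(2S,10Z)-2-(tert-butyldimethylsilyloxy)heptadec-10-en-1-yl]-2,2-dimethoxy-7-oxabicyclo[2.2.1]heptan-5-yl acetate | CCCCCC/C=C\CCCCCCC[C@H](O[Si](C)(C)C(C)(C)C)C[C@]12C[C@H](OC(C)=O)[C@H](O1)CC2(OC)OC | intermediate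
19 | (1S,4R,5S)-1-[(2S,10Z)-2-(tert-butyldimethylsilyloxy)heptadec-10-en-1-yl]-2,2-dimethoxy-7-oxabicyclo[2.2.1]heptan-5-ol | CCCCCC/C=C\CCCCCCC[C@H](O[Si](C)(C)C(C)(C)C)C[C@]12C[C@H](O)[C@H](O1)CC2(OC)OC | intermediate
20 | (1R,4R,5S)-5-hydroxy-1-[(2S,10Z)-2-hydroxyheptadec-10-en-1-yl]-7-oxabicyclo[2.2.1]heptan-2-one | CCCCCC/C=C\CCCCCCC[C@H](O)C[C@]12C[C@H](O)[C@H](O1)CC2=O | intermediate
21 | (4S,6R)-4,6-dihydroxy-6-[(2S,10Z)-2-hydroxyheptadec-10-en-1-yl]cyclohex-2-en-1-one | CCCCCC/C=C\CCCCCCC[C@H](O)C[C@@]1(O)C[C@H](O)C=CC1=O | target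

**Step count**

Total: 13 steps. Longest linear sequence: 12 steps (steps 2 to 13, from oct-1-yne); step 1 is the only side branch.

**Three steps most likely to fail**

Step 7. What may go wrong: no discrimination between the two furan faces, a modest exo share at equilibrium, and partial cycloreversion on silica, so that 15 cannot be obtained clean at the enol-ether stage. The fallback sets out from 13 and 14 and gives up separation at that stage. The mixture of 15 and the exo adduct of opposite bridgehead sense F1 is taken through steps 8 to 10 as 16 with the ketal F2, 17 with the acetate F3, and 18 with the (Z)-alkene acetate F4; endo isomers are removed at the ketal stage, where reversion is no longer possible. The pair is then differentiated by an enzyme instead of silica: a lipase (for example Candida rugosa lipase, pH 7 phosphate buffer/acetone, rt), a known tool for resolving esters of 7-oxabicyclo[2.2.1]heptanols, should hydrolyse the acetate of one bicyclic series only. If 18 is accepted, alcohol 19 forms and is separated from unchanged F4. If F4 is accepted, the alcohol F5 is removed and recovered 18 goes through step 11. Either way the route is rejoined at 19.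

Step 13. What may go wrong: the product stays in contact with base, and the 4-hydroxy enone isomerises to the 1,4-dione, dehydrates towards an alkylhydroquinone or undergoes an α-ketol shift. The fallback sets out from 20 and uses soft, silyl-mediated enolisation. TMSOTf (5 equiv) and Et3N in CH2Cl2 at −78 to 0 °C silylate both hydroxyls and convert the ketone into the silyl enol ether F6. Under the same Lewis-acidic silyl triflate the bridge opens to the tris(trimethylsilyl) ether F7 of the target, a known way of opening 7-oxabicyclo[2.2.1]heptan-2-ones. HF·pyridine in THF at 0 °C then removes the three silyl groups under acidic conditions, which the hydroxy enone tolerates, and the route is rejoined at 21.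

Step 9. What may go wrong: slow migration at a methyl ketone whose migrating carbon carries a β-oxygen, so that long exposure to peracid and carboxylic acid cleaves the ketal (the strained ring ketone would then be oxidised first) or attacks the alkyne. The fallback sets out from 16 and replaces the peracid by a Criegee sequence. Wittig methylenation (Ph3P=CH2 from Ph3PCH3Br and KN(SiMe3)2, THF, 0 °C) gives the isopropenyl compound F8. Ozonolysis in CH2Cl2/MeOH with NaHCO3 at −78 °C, dosed to the first excess of ozone, should consume the 1,1-disubstituted alkene far faster than the internal alkyne and gives the α-methoxy hydroperoxide F9. Ac2O, Et3N and DMAP then induce the Criegee rearrangement with retention at the migrating carbon, and the route is rejoined at acetate 17.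

**Further compounds**

F1 | step 7 | exo adduct of opposite bridgehead sense, (1R,4S,5R) diastereomer of 15 | CCCCCCC#CCCCCCCC[C@H](O[Si](C)(C)C(C)(C)C)C[C@@]12C[C@@H](C(C)=O)[C@@H](O1)C=C2OC
F2 | step 7 | (1R,4S,5R) diastereomer of ketal 16 | CCCCCCC#CCCCCCCC[C@H](O[Si](C)(C)C(C)(C)C)C[C@@]12C[C@@H](C(C)=O)[C@@H](O1)CC2(OC)OC
F3 | step 7 | (1R,4S,5R) diastereomer of acetate 17 | CCCCCCC#CCCCCCCC[C@H](O[Si](C)(C)C(C)(C)C)C[C@@]12C[C@@H](OC(C)=O)[C@@H](O1)CC2(OC)OC
F4 | step 7 | (1R,4S,5R) diastereomer of (Z)-alkene acetate 18 | CCCCCC/C=C\CCCCCCC[C@H](O[Si](C)(C)C(C)(C)C)C[C@@]12C[C@@H](OC(C)=O)[C@@H](O1)CC2(OC)OC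
F5 | step 7 | (1R,4S,5R) diastereomer of alcohol 19 | CCCCCC/C=C\CCCCCCC[C@H](O[Si](C)(C)C(C)(C)C)C[C@@]12C[C@@H](O)[C@@H](O1)CC2(OC)OC
F6 | step 13 | silyl enol ether of 20 with both hydroxyls as trimethylsilyl ethers | CCCCCC/C=C\CCCCCCC[C@H](O[Si](C)(C)C)C[C@]12C[C@H](O[Si](C)(C)C)[C@H](O1)C=C2O[Si](C)(C)C
F7 | step 13 | tris(trimethylsilyl) ether of 21 | CCCCCC/C=C\CCCCCCC[C@H](O[Si](C)(C)C)C[C@@]1(O[Si](C)(C)C)C[C@H](O[Si](C)(C)C)C=CC1=O
F8 | step 9 | isopropenyl analogue of 16 (acetyl C=O replaced by C=CH2) | CCCCCCC#CCCCCCCC[C@H](O[Si](C)(C)C(C)(C)C)C[C@]12C[C@H](C(C)=C)[C@H](O1)CC2(OC)OC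
F9 | step 9 | α-methoxy hydroperoxide from F8 (C5 substituent C(CH3)(OCH3)OOH, mixture at that carbon) | CCCCCCC#CCCCCCCC[C@H](O[Si](C)(C)C(C)(C)C)C[C@]12C[C@H](C(C)(OC)OO)[C@H](O1)CC2(OC)OC
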